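**Strategy.** The route rests on cutting ring B of the methylated flavone (unit 1) back to methyl coumalate and an aryl siloxyalkyne. Ring B carries carbon at C1', the apigenin C8'' aryl at C3' and oxygen at C4'. An inverse-demand pyrone Diels–Alder addition with CO2 extrusion lays down this pattern, forming C2'–C3' and C4'–C5' in one operation, while the hindered C3'–C8'' bond is already present as the aryl–alkyne bond. The precursor is a triisopropylsilyl ynol ether of a phloroglucinol ring with differentiated oxygens (two benzyl, one methoxymethyl marking O1''). Both pyranone rings are then grown outwards: unit 2 by ynone cyclisation, unit 1 by Claisen condensation and cyclodehydration.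

Key step: step 5

Assumption: the target SMILES carries no stereodescriptor, so the C3'–C8'' biaryl axis is taken as configurationally unassigned; no stereocentre formed on the way survives to the target.

**Route**

Step 1
Reactants: 1 2,4,6-trihydroxybenzaldehyde
Product: 2 2,4-bis(benzyloxy)-6-hydroxybenzaldehyde
Conditions: BnBr (2.1 equiv), K2CO3, DMF, 0 °C to rt
Reagents that add atoms: benzyl bromide, BrCc1ccccc1
Why: Williamson etherification should stop at the dibenzyl ether because the last ortho-hydroxyl is held in a hydrogen bond to the formyl group and is the least nucleophilic.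

Step 2
Reactants: 2 2,4-bis(benzyloxy)-6-hydroxybenzaldehyde
Product: 3 2,4-bis(benzyloxy)-6-(methoxymethoxy)benzaldehyde
Conditions: NaH, MOMCl, DMF, 0 °C to rt
Reagents that add atoms: chloromethyl methyl ether, COCCl
Why: Irreversible deprotonation breaks the chelate and O-alkylation of the sodium phenoxide gives the methoxymethyl acetal that marks the future O1''.

Step 3
Reactants: 3 2,4-bis(benzyloxy)-6-(methoxymethoxy)benzaldehyde
Product: 4 1,5-bis(benzyloxy)-2-ethynyl-3-(methoxymethoxy)benzene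
Conditions: dimethyl (1-diazo-2-oxopropyl)phosphonate, K2CO3, MeOH/THF, rt
Reagents that add atoms: dimethyl (1-diazo-2-oxopropyl)phosphonate, COP(=O)(OC)C(=[N+]=[N-])C(C)=O
Why: Seyferth–Gilbert homologation in the Ohira–Bestmann variant converts non-enolisable aryl aldehydes into terminal alkynes under mild base that leaves the ethers untouched.

Step 4
Reactants: 4 1,5-bis(benzyloxy)-2-ethynyl-3-(methoxymethoxy)benzene
Product: 7 {[2,4-bis(benzyloxy)-6-(methoxymethoxy)phenyl]ethynyl}oxy-triisopropylsilane, via lithium acetylide 5 (not isolated), via lithium ynolate 6 (not isolated)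
Conditions: n-BuLi, THF, −78 °C; t-BuOOLi (from t-BuOOH and LiN(SiMe3)2), −78 to 0 °C; TIPSOTf, −78 to 0 °C; Et3N-buffered work-up
Reagents that add atoms: tert-butyl hydroperoxide, CC(C)(C)OO; triisopropylsilyl trifluoromethanesulfonate, CC(C)[Si](OS(=O)(=O)C(F)(F)F)(C(C)C)C(C)C
Why: Acetylide oxygenation by attack on the peroxide oxygen of lithium tert-butyl peroxide gives the lithium ynolate, which the bulky silyl triflate should trap on oxygen (ynolate O-silylation) rather than on carbon.

Step 5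
Reactants: 7 {[2,4-bis(benzyloxy)-6-(methoxymethoxy)phenyl]ethynyl}oxy-triisopropylsilane; 8 methyl coumalate (methyl 2-oxo-2H-pyran-5-carboxylate)
Product: 10 methyl 3-[2,4-bis(benzyloxy)-6-(methoxymethoxy)phenyl]-4-(triisopropylsilyloxy)benzoate, via bicyclic lactone 9 (not isolated)
Conditions: 8 (2 equiv), PhMe, 100 °C, sealed tube (base-washed glass)
Reagents that add atoms: none
Why: Proposed new method: the closest known reactions are the inverse-electron-demand Diels–Alder additions of methyl coumalate to ynamines, ketene acetals and enol ethers, which give benzoates after CO2 loss, and a 1-siloxyalkyne is the oxygen analogue of an ynamine that has not been shown on a 2-pyrone. The aryl-bearing carbon of 7 is its nucleophilic terminus (β to oxygen) and C6 of 8 is the most electrophilic diene terminus (β to the ester, vinylogous to the lactone carbonyl), so an asynchronous (4+2) addition should form C6–C(aryl) first and C3–C(OSi) second. Ring B thus closes by intermolecular cycloaddition, both ring bonds coming from the two partners, to give the bridged lactone 9. Retro-(4+2) loss of CO2 from 9 should be fast at this temperature and aromatises the ring without an oxidant, and the two bridgehead stereocentres of 9 vanish with it, so no stereocentre needs control. The selectivity needed is regiochemical (aryl at C3', oxygen at C4' para to the ester) and is secured by the matched polarisation of the partners. The linear alkyne brings in the 2,6-dioxygenated aryl group without the steric cost of a biaryl coupling, and the bulky silyl group should hold back silyl migration to a silylketene.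

Step 6
Reactants: 10 methyl 3-[2,4-bis(benzyloxy)-6-(methoxymethoxy)phenyl]-4-(triisopropylsilyloxy)benzoate
Product: 11 methyl 4-(benzyloxy)-3-[2,4-bis(benzyloxy)-6-(methoxymethoxy)phenyl]benzoate
Conditions: CsF (3 equiv), BnBr (2 equiv), DMF, rt
Reagents that add atoms: benzyl bromide, BrCc1ccccc1
Why: Fluoride cleaves the aryl silyl ether and the caesium phenoxide is benzylated in the same pot (Williamson etherification), giving a C4' ether that survives the later strong-base step.

Step 7
Reactants: 11 methyl 4-(benzyloxy)-3-[2,4-bis(benzyloxy)-6-(methoxymethoxy)phenyl]benzoate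
Product: 12 methyl 4-(benzyloxy)-3-[2,4-bis(benzyloxy)-6-hydroxyphenyl]benzoate
Conditions: HCl (1.25 M in MeOH), THF, 45 °C
Reagents that add atoms: none
Why: Acid-catalysed acetal exchange removes only the methoxymethyl group, since benzyl ethers and the methyl ester are inert to methanolic HCl.

Step 8
Reactants: 12 methyl 4-(benzyloxy)-3-[2,4-bis(benzyloxy)-6-hydroxyphenyl]benzoate
Product: 13 methyl 4-(benzyloxy)-3-[4,6-bis(benzyloxy)-3-formyl-2-hydroxyphenyl]benzoate
Conditions: MgCl2, Et3N, (CH2O)n, MeCN, reflux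
Reagents that add atoms: paraformaldehyde (formaldehyde), C=O
Why: In the Casnati–Skattebøl formylation the magnesium phenoxide delivers formaldehyde to the only free position ortho to the hydroxyl, which is the future C4a''.

Step 9
Reactants: 13 methyl 4-(benzyloxy)-3-[4,6-bis(benzyloxy)-3-formyl-2-hydroxyphenyl]benzoate; 14 1-(benzyloxy)-4-ethynylbenzene
Product: 16 methyl 4-(benzyloxy)-3-{4,6-bis(benzyloxy)-3-[3-(4-benzyloxyphenyl)-1-hydroxyprop-2-yn-1-yl]-2-hydroxyphenyl}benzoate (racemic carbinol), via lithium acetylide 15 (not isolated)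
Conditions: 14 (3 equiv), n-BuLi (2.9 equiv), THF, −78 °C; then 13, −78 to −20 °C; aq NH4Cl
Reagents that add atoms: none
Why: Acetylide 1,2-addition to the aldehyde (the first equivalent deprotonates the phenol) should spare the methyl ester at low temperature; the new carbinol centre forms without control and is erased in step 10.

Step 10
Reactants: 16 methyl 4-(benzyloxy)-3-{4,6-bis(benzyloxy)-3-[3-(4-benzyloxyphenyl)-1-hydroxyprop-2-yn-1-yl]-2-hydroxyphenyl}benzoate
Product: 18 methyl 4-(benzyloxy)-3-{5,7-bis(benzyloxy)-2-[4-(benzyloxy)phenyl]-4-oxo-4H-chromen-8-yl}benzoate, via ynone 17 (not isolated)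
Conditions: MnO2 (activated, excess), CH2Cl2, rt; filter, evaporate; then DMAP (0.2 equiv), DMF, 40 °C
Reagents that add atoms: none
Why: MnO2 oxidation of the benzylic propargylic alcohol gives the ortho-hydroxyaryl ynone, and nucleophilic catalysis by DMAP (conjugate addition, then phenoxide addition–elimination at the β-carbon) should direct the oxa-Michael closure to the 6-endo flavone and not the 5-exo aurone.

Step 11
Reactants: 19 2,6-dimethoxytoluene
Product: 21 3,5-dimethoxy-4-methylphenol, via arylboronate 20 (not isolated)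
Conditions: [Ir(OMe)(cod)]2 (1.5 mol%), 4,4'-di-tert-butyl-2,2'-bipyridine (3 mol%), B2pin2 (1 equiv), cyclohexane, 80 °C; then KHSO5 (as Oxone), acetone/H2O, rt
Reagents that add atoms: potassium peroxymonosulfate, [K+].OOS(=O)(=O)[O-]
Why: Sterically controlled iridium-catalysed C–H borylation of a 1,2,3-trisubstituted benzene goes to the one C–H flanked by two hydrogens (para to the methyl), and oxidation of the C–B bond gives the phenol.

Step 12
Reactants: 21 3,5-dimethoxy-4-methylphenol
Product: 23 1-(6-hydroxy-2,4-dimethoxy-3-methylphenyl)ethan-1-one, via difluoroboron chelate 22 (not isolated)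
Conditions: Ac2O, BF3·OEt2, 80 °C; then NaOAc, EtOH/H2O, reflux
Reagents that add atoms: acetic anhydride, CC(=O)OC(C)=O
Why: O-acetylation followed by BF3-mediated Fries/Friedel–Crafts acylation can only go to the two equivalent positions ortho to the hydroxyl, since the para position carries the methyl group; the boron chelate is hydrolysed on work-up.

Step 13
Reactants: 18 methyl 4-(benzyloxy)-3-{5,7-bis(benzyloxy)-2-[4-(benzyloxy)phenyl]-4-oxo-4H-chromen-8-yl}benzoate; 23 1-(6-hydroxy-2,4-dimethoxy-3-methylphenyl)ethan-1-one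
Product: 25 8-[2-(benzyloxy)-5-(5,7-dimethoxy-6-methyl-4-oxo-4H-chromen-2-yl)phenyl]-5,7-bis(benzyloxy)-2-[4-(benzyloxy)phenyl]-4H-chromen-4-one, via diketone 24 (not isolated)
Conditions: 23 (2 equiv), NaH (6 equiv), THF/DMF, 0 to 40 °C; AcOH quench, extraction; then TsOH·H2O (0.2 equiv), PhMe, 80 °C
Reagents that add atoms: none
Why: Crossed Claisen condensation of the phenoxide–enolate dianion of 23 with the methyl ester gives the 1,3-diketone directly, and acid-catalysed cyclodehydration through the single free hydroxyl (para to the methyl-bearing carbon) closes the pyranone of unit 1 with the methyl group at C6.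

Step 14
Reactants: 25 8-[2-(benzyloxy)-5-(5,7-dimethoxy-6-methyl-4-oxo-4H-chromen-2-yl)phenyl]-5,7-bis(benzyloxy)-2-[4-(benzyloxy)phenyl]-4H-chromen-4-one
Product: 26 5,7-dihydroxy-8-[2-hydroxy-5-(5-hydroxy-7-methoxy-6-methyl-4-oxo-4H-chromen-2-yl)phenyl]-2-(4-hydroxyphenyl)-4H-chromen-4-one (CNP0113589.0)
Conditions: BCl3 (12 equiv), pentamethylbenzene (12 equiv), CH2Cl2, −78 °C to rt; MeOH quench
Reagents that add atoms: none
Why: Lewis-acid ether cleavage should remove the four benzyl groups (cations trapped by pentamethylbenzene) and, through the six-membered boron chelate with the C4 carbonyl, only the peri C5 methyl ether, leaving the non-chelated C7 methyl ether.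

**Compound list**

1 | 2,4,6-trihydroxybenzaldehyde | O=Cc1c(O)cc(O)cc1O | starting material
2 | 2,4-bis(benzyloxy)-6-hydroxybenzaldehyde | O=Cc1c(O)cc(OCc2ccccc2)cc1OCc1ccccc1 | intermediate
3 | 2,4-bis(benzyloxy)-6-(methoxymethoxy)benzaldehyde | O=Cc1c(OCOC)cc(OCc2ccccc2)cc1OCc1ccccc1 | intermediate
4 | 1,5-bis(benzyloxy)-2-ethynyl-3-(methoxymethoxy)benzene | C#Cc1c(OCOC)cc(OCc2ccccc2)cc1OCc1ccccc1 | intermediate
5 | lithium [2,4-bis(benzyloxy)-6-(methoxymethoxy)phenyl]acetylide | [Li]C#Cc1c(OCOC)cc(OCc2ccccc2)cc1OCc1ccccc1 | intermediate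
6 | lithium 2-[2,4-bis(benzyloxy)-6-(methoxymethoxy)phenyl]ethynolate | [Li]OC#Cc1c(OCOC)cc(OCc2ccccc2)cc1OCc1ccccc1 | intermediate
7 | {[2,4-bis(benzyloxy)-6-(methoxymethoxy)phenyl]ethynyl}oxy-triisopropylsilane | CC(C)[Si](C(C)C)(C(C)C)OC#Cc1c(OCOC)cc(OCc2ccccc2)cc1OCc1ccccc1 | intermediate
8 | methyl coumalate (methyl 2-oxo-2H-pyran-5-carboxylate) | COC(=O)c1ccc(=O)oc1 | starting material
9 | methyl 6-[2,4-bis(benzyloxy)-6-(methoxymethoxy)phenyl]-3-oxo-5-(triisopropylsilyloxy)-2-oxabicyclo[2.2.2]octa-5,7-diene-7-carboxylate (racemic) | COC(=O)C1=CC2C(=O)OC1C(c1c(OCOC)cc(OCc3ccccc3)cc1OCc1ccccc1)=C2O[Si](C(C)C)(C(C)C)C(C)C | intermediate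
10 | methyl 3-[2,4-bis(benzyloxy)-6-(methoxymethoxy)phenyl]-4-(triisopropylsilyloxy)benzoate | COC(=O)c1ccc(O[Si](C(C)C)(C(C)C)C(C)C)c(-c2c(OCOC)cc(OCc3ccccc3)cc2OCc2ccccc2)c1 | intermediate
11 | methyl 4-(benzyloxy)-3-[2,4-bis(benzyloxy)-6-(methoxymethoxy)phenyl]benzoate | COC(=O)c1ccc(OCc2ccccc2)c(-c2c(OCOC)cc(OCc3ccccc3)cc2OCc2ccccc2)c1 | intermediate
12 | methyl 4-(benzyloxy)-3-[2,4-bis(benzyloxy)-6-hydroxyphenyl]benzoate | COC(=O)c1ccc(OCc2ccccc2)c(-c2c(O)cc(OCc3ccccc3)cc2OCc2ccccc2)c1 | intermediate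
13 | methyl 4-(benzyloxy)-3-[4,6-bis(benzyloxy)-3-formyl-2-hydroxyphenyl]benzoate | COC(=O)c1ccc(OCc2ccccc2)c(-c2c(O)c(C=O)c(OCc3ccccc3)cc2OCc2ccccc2)c1 | intermediate
14 | 1-(benzyloxy)-4-ethynylbenzene | C#Cc1ccc(OCc2ccccc2)cc1 | starting material
15 | lithium (4-benzyloxyphenyl)acetylide | [Li]C#Cc1ccc(OCc2ccccc2)cc1 | intermediate
16 | methyl 4-(benzyloxy)-3-{4,6-bis(benzyloxy)-3-[3-(4-benzyloxyphenyl)-1-hydroxyprop-2-yn-1-yl]-2-hydroxyphenyl}benzoate (racemic) | COC(=O)c1ccc(OCc2ccccc2)c(-c2c(O)c(C(O)C#Cc3ccc(OCc4ccccc4)cc3)c(OCc3ccccc3)cc2OCc2ccccc2)c1 | intermediate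
17 | methyl 4-(benzyloxy)-3-{4,6-bis(benzyloxy)-3-[3-(4-benzyloxyphenyl)prop-2-ynoyl]-2-hydroxyphenyl}benzoate | COC(=O)c1ccc(OCc2ccccc2)c(-c2c(O)c(C(=O)C#Cc3ccc(OCc4ccccc4)cc3)c(OCc3ccccc3)cc2OCc2ccccc2)c1 | intermediate
18 | methyl 4-(benzyloxy)-3-{5,7-bis(benzyloxy)-2-[4-(benzyloxy)phenyl]-4-oxo-4H-chromen-8-yl}benzoate | COC(=O)c1ccc(OCc2ccccc2)c(-c2c(OCc3ccccc3)cc(OCc3ccccc3)c3c(=O)cc(-c4ccc(OCc5ccccc5)cc4)oc23)c1 | intermediate
19 | 2,6-dimethoxytoluene | COc1cccc(OC)c1C | starting material
20 | 2-(3,5-dimethoxy-4-methylphenyl)-4,4,5,5-tetramethyl-1,3,2-dioxaborolane | COc1cc(B2OC(C)(C)C(C)(C)O2)cc(OC)c1C | intermediate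
21 | 3,5-dimethoxy-4-methylphenol | COc1cc(O)cc(OC)c1C | intermediate
22 | O,O-difluoroboron chelate of ketone 23 (BF2 bridging the phenol oxygen and the acetyl oxygen) | CC1=[O+][B-](F)(F)Oc2cc(OC)c(C)c(OC)c12 | intermediate
23 | 1-(6-hydroxy-2,4-dimethoxy-3-methylphenyl)ethan-1-one | CC(=O)c1c(O)cc(OC)c(C)c1OC | intermediate
24 | 1-(6-hydroxy-2,4-dimethoxy-3-methylphenyl)-3-(4-(benzyloxy)-3-{5,7-bis(benzyloxy)-2-[4-(benzyloxy)phenyl]-4-oxo-4H-chromen-8-yl}phenyl)propane-1,3-dione | COc1cc(O)c(C(=O)CC(=O)c2ccc(OCc3ccccc3)c(-c3c(OCc4ccccc4)cc(OCc4ccccc4)c4c(=O)cc(-c5ccc(OCc6ccccc6)cc5)oc34)c2)c(OC)c1C | intermediate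
25 | 8-[2-(benzyloxy)-5-(5,7-dimethoxy-6-methyl-4-oxo-4H-chromen-2-yl)phenyl]-5,7-bis(benzyloxy)-2-[4-(benzyloxy)phenyl]-4H-chromen-4-one | COc1cc2oc(-c3ccc(OCc4ccccc4)c(-c4c(OCc5ccccc5)cc(OCc5ccccc5)c5c(=O)cc(-c6ccc(OCc7ccccc7)cc6)oc45)c3)cc(=O)c2c(OC)c1C | intermediate
26 | 5,7-dihydroxy-8-[2-hydroxy-5-(5-hydroxy-7-methoxy-6-methyl-4-oxo-4H-chromen-2-yl)phenyl]-2-(4-hydroxyphenyl)-4H-chromen-4-one (CNP0113589.0) | COc1cc2oc(-c3ccc(O)c(-c4c(O)cc(O)c5c(=O)cc(-c6ccc(O)cc6)oc45)c3)cc(=O)c2c(O)c1C | target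

**Step count and risk**

Total step count: 14. Longest linear sequence: 12 steps (steps 1 to 10, then 13 and 14); steps 11 and 12 form the side branch to ketone 23.

Steps most likely to fail:

1. Step 5 (the labelled key step). The siloxyalkyne may isomerise to a silylketene or be protonated before it adds, the flanking ortho-alkoxy groups may slow the first bond formation, or the zwitterion may collapse to a (2+2) adduct. Fallback by known cross-coupling, setting out from aldehyde 3: Baeyer–Villiger oxidation (mCPBA, NaHCO3, CH2Cl2) would give 2,4-bis(benzyloxy)-6-(methoxymethoxy)phenyl formate F1. Methanolysis (K2CO3, MeOH) would give 2,4-bis(benzyloxy)-6-(methoxymethoxy)phenol F2, and Tf2O/pyridine would give 2,4-bis(benzyloxy)-6-(methoxymethoxy)phenyl trifluoromethanesulfonate F3. Suzuki–Miyaura coupling of F3 with methyl 4-(benzyloxy)-3-(4,4,5,5-tetramethyl-1,3,2-dioxaborolan-2-yl)benzoate F4 would then give biaryl 11, where the route is rejoined. F4 would come from commercial methyl 4-(benzyloxy)-3-bromobenzoate by Miyaura borylation (B2pin2, Pd(dppf)Cl2, KOAc, dioxane). The coupling conditions would be Pd(OAc)2, SPhos, K3PO4, toluene/water, 100 °C.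

2. Step 4. The ynolate may be over-oxidised by excess peroxide, silylation may go to carbon, or the electron-rich siloxyalkyne may hydrolyse during work-up and chromatography. Fallback that makes the ynolate from an ester instead of an acetylide, setting out from aldehyde 3: Pinnick oxidation (NaClO2, NaH2PO4, 2-methyl-2-butene, t-BuOH/H2O) would give 2,4-bis(benzyloxy)-6-(methoxymethoxy)benzoic acid F5. Methylation (MeI, K2CO3, DMF) would give methyl 2,4-bis(benzyloxy)-6-(methoxymethoxy)benzoate F6. Under Kowalski homologation conditions (CH2Br2, lithium 2,2,6,6-tetramethylpiperidide, THF, −78 °C; then LiN(SiMe3)2) this would form lithium 1-[2,4-bis(benzyloxy)-6-(methoxymethoxy)phenyl]-2,2-dibromoethen-1-olate F7. Bromine–lithium exchange with n-BuLi and carbenoid rearrangement on warming would give ynolate 6, which is silylated as in step 4 to give 7.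

3. Step 13. The electron-rich methyl ester may acylate the hindered enolate only partly, or the enolate may attack the pyranone of unit 2, so that conversion of the late intermediate stalls. Fallback by the stepwise Baker–Venkataraman sequence, setting out from ester 18: saponification (LiOH, THF/MeOH/H2O, rt) would give 4-(benzyloxy)-3-{5,7-bis(benzyloxy)-2-[4-(benzyloxy)phenyl]-4-oxo-4H-chromen-8-yl}benzoic acid F8. Esterification with the phenol of 23 (EDC·HCl, DMAP, CH2Cl2) would give 2-acetyl-3,5-dimethoxy-4-methylphenyl 4-(benzyloxy)-3-{5,7-bis(benzyloxy)-2-[4-(benzyloxy)phenyl]-4-oxo-4H-chromen-8-yl}benzoate F9. Baker–Venkataraman acyl shift (KOH, pyridine, 50 °C) would deliver diketone 24, which is cyclodehydrated as in step 13 to give 25.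

**Further compounds**

F1 | step 5 | 2,4-bis(benzyloxy)-6-(methoxymethoxy)phenyl formate | O=COc1c(OCOC)cc(OCc2ccccc2)cc1OCc1ccccc1
F2 | step 5 | 2,4-bis(benzyloxy)-6-(methoxymethoxy)phenol | Oc1c(OCOC)cc(OCc2ccccc2)cc1OCc1ccccc1
F3 | step 5 | 2,4-bis(benzyloxy)-6-(methoxymethoxy)phenyl trifluoromethanesulfonate | O=S(=O)(Oc1c(OCOC)cc(OCc2ccccc2)cc1OCc1ccccc1)C(F)(F)F
F4 | step 5 | methyl 4-(benzyloxy)-3-(4,4,5,5-tetramethyl-1,3,2-dioxaborolan-2-yl)benzoate | COC(=O)c1ccc(OCc2ccccc2)c(B2OC(C)(C)C(C)(C)O2)c1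
F5 | step 4 | 2,4-bis(benzyloxy)-6-(methoxymethoxy)benzoic acid | OC(=O)c1c(OCOC)cc(OCc2ccccc2)cc1OCc1ccccc1
F6 | step 4 | methyl 2,4-bis(benzyloxy)-6-(methoxymethoxy)benzoate | COC(=O)c1c(OCOC)cc(OCc2ccccc2)cc1OCc1ccccc1
F7 | step 4 | lithium 1-[2,4-bis(benzyloxy)-6-(methoxymethoxy)phenyl]-2,2-dibromoethen-1-olate | [Li]OC(=C(Br)Br)c1c(OCOC)cc(OCc2ccccc2)cc1OCc1ccccc1
F8 | step 13 | 4-(benzyloxy)-3-{5,7-bis(benzyloxy)-2-[4-(benzyloxy)phenyl]-4-oxo-4H-chromen-8-yl}benzoic acid | OC(=O)c1ccc(OCc2ccccc2)c(-c2c(OCc3ccccc3)cc(OCc3ccccc3)c3c(=O)cc(-c4ccc(OCc5ccccc5)cc4)oc23)c1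
F9 | step 13 | 2-acetyl-3,5-dimethoxy-4-methylphenyl 4-(benzyloxy)-3-{5,7-bis(benzyloxy)-2-[4-(benzyloxy)phenyl]-4-oxo-4H-chromen-8-yl}benzoate | CC(=O)c1c(OC(=O)c2ccc(OCc3ccccc3)c(-c3c(OCc4ccccc4)cc(OCc4ccccc4)c4c(=O)cc(-c5ccc(OCc6ccccc6)cc5)oc34)c2)cc(OC)c(C)c1OC
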